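All runs were generated by integration on assumed constants, and the scatter is random.

Leave the flask closed and add nothing. It is the grey run itself, and reagent is the limiting reagent: c(reagent) of 0.0550 M pays for 55.0 % of the two substrates together.

- grey: left-handed substrate 0.050 M; right-handed substrate 0.050 M; reagent 0.055 M; free catalyst 0.25 mM; the very flask that is asked about, followed so far
- flask: left-handed substrate 0.050 M; reagent 0.0550 M; free catalyst 0.25 mM; right-handed substrate 0.050 M; time 2.0 d

grey run (percent of the left-handed substrate and right-handed substrate together charged)

| time / h | left-handed substrate / % | right-handed substrate / % |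
|---|---|---|
| 2.00 | 27.9 | 50.3 |
| 4.00 | 17.4 | 49.0 |
| 10.0 | 7.4 | 44.4 |
| 25.0 | 9.5 | 36.7 |

(scatter of a reading: 0.5 percentage points)

- free catalyst is single-handed; left-handed substrate and right-handed substrate are mirror images of each other, charged as a racemate, each of them at the stated concentration
- an excess is the difference of the two amounts in percent of their sum
- an excess is below zero if the other one leads

* part of the left-handed substrate and right-handed substrate charged together that has reacted at 2.0 d
* excess of left-handed product over right-handed product in the product at 2.0 d
* excess of right-handed substrate over left-handed substrate among what is left of the two at 2.0 d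

After 4.00 h the left-handed substrate stood at 17.4 % and the right-handed at 49.0 %, so I read the later fall of the right-handed substrate as racemization. From 10.0 h to 25.0 h it lost 7.7 percentage points while right-handed minus left-handed averaged 32.1 %. Each turnover narrows that gap by two, which gives 21.7 h, the gap half-life, the time in which racemization halves the gap between the substrates.

At 25.0 h the gap read 27.2 %, with reagent for 1.20 % more. The 23.0 h still to run exceed the gap half-life, so don't sample early. I expect a gap of 13.6 % over 45.0 % of substrate left, so eS near 30.2 %.

The forecast gives c 54.9 %, eP 87 % and eS 33 %, the last above my figure, holding that “the substrate must be racemizing slowly”.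

    reagent + catalyst intermediate B → free catalyst + right-handed product (k = 390 L mol⁻¹ h⁻¹)
    2 free catalyst ⇌ resting dimer (K = 9100 L mol⁻¹, k = 4600 L mol⁻¹ h⁻¹)
    left-handed substrate ⇌ right-handed substrate (k = 0.0170 h⁻¹)
    reagent + catalyst intermediate A → free catalyst + left-handed product (k = 1100 L mol⁻¹ h⁻¹)
    free catalyst + left-handed substrate ⇌ catalyst intermediate A (K = 460 L mol⁻¹, k = 2.00 × 10⁵ L mol⁻¹ h⁻¹)
    free catalyst + right-handed substrate ⇌ catalyst intermediate B (K = 9.20 L mol⁻¹, k = 84000 L mol⁻¹ h⁻¹)
    free catalyst ⇌ dormant form (K = 0.540, k = 0.940 h⁻¹)

The flask gives c 55.2 %, eP 96.0 % and eS 27.6 %. Right-handed product stands at 1.09 % of the charge, against the forecast's 3.5. Now take the neighbour flask charged with 0.033 M of reagent, where c is 33.2 % and nearly all of the product is left-handed. As a rough estimate, counting that product as made at the start, the gap in that neighbour flask begins near 33.2 %, and the gap half-life as read from the grey run puts it near 7.17 % by 2.0 d. That neighbour flask holds a gap of 7.39 %.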